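**Retrosynthetic overview**
1. Benzil ⇒ deoxybenzoin. The second C=O is the last bond made, a C–O bond formed by aerobic oxygenation of the ArCO–CH2–Ar' methylene. This is the key step.
2. C8 prenyl ⇒ C8–H, by Friedel–Crafts prenylation at the only free carbon of ring A.
3. Pyran ring C ⇒ opened at its O1–C2 bond, which is closed by oxa-6π electrocyclisation of an ortho-quinone methide made from a C5 enal and the resorcinol part of ring A.
4. Deoxybenzoin ⇒ phloroglucinol monomethyl ether (ring A, brings the OMe) plus an arylacetic acid (ring B), joined by Friedel–Crafts acylation. No protecting groups are used.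
5. Ring order: rings A and B are bought, and ring C is the only ring formed (step 2).

Assumption: the target SMILES has no stereocentre and no stereogenic double bond, so the compound is achiral and no stereocontrol is needed.

**Step 1**
Reactants: 1 5-methoxyresorcinol; 2 4-hydroxyphenylacetic acid
Product: 3 1-(2,4-dihydroxy-6-methoxyphenyl)-2-(4-hydroxyphenyl)ethan-1-one
Conditions: BF3·OEt2 (as solvent), 85 °C, 2 h; then aq NaOAc; chromatography
Reagents that add atoms: none
Why: Friedel–Crafts acylation, in which the phloroglucinol-type ring reacts at one of its two equivalent positions (para to one OH, ortho to the other), the product is held as a chelated ortho-hydroxy ketone, ring B is far less nucleophilic, and the minor symmetrical 2,6-dihydroxy-4-methoxy isomer is removed by chromatography; no stereocentre is formed.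

**Step 2**
Reactants: 3 1-(2,4-dihydroxy-6-methoxyphenyl)-2-(4-hydroxyphenyl)ethan-1-one; 4 3-methylbut-2-enal (prenal, 1.5 equiv)
Product: 6 1-(5-hydroxy-7-methoxy-2,2-dimethyl-2H-chromen-6-yl)-2-(4-hydroxyphenyl)ethan-1-one, via ortho-quinone methide 5 (not isolated)
Conditions: ethylenediammonium diacetate (EDDA, 10 mol %), toluene–DMF 9:1, 105 °C, 8 h
Reagents that add atoms: none
Why: Formal [3+3] chromene annulation (Knoevenagel-type condensation, then oxa-6π electrocyclisation), in which the iminium ion of 4 is attacked by the carbon between the two hydroxyls, amine loss gives 5, and the O1–C2 bond closes through the free para oxygen because closure through the other oxygen would cost the hydrogen bond to the ketone; the simple phenol of ring B does not react and no stereocentre is formed.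

**Step 3**
Reactants: 6 1-(5-hydroxy-7-methoxy-2,2-dimethyl-2H-chromen-6-yl)-2-(4-hydroxyphenyl)ethan-1-one; 7 2-methylbut-3-en-2-ol (1.5 equiv, slow addition)
Product: 8 1-[5-hydroxy-7-methoxy-2,2-dimethyl-8-(3-methylbut-2-en-1-yl)-2H-chromen-6-yl]-2-(4-hydroxyphenyl)ethan-1-one
Conditions: BF3·OEt2 (50 mol %), 1,4-dioxane, 20 °C, 4 h
Reagents that add atoms: none
Why: Friedel–Crafts prenylation, in which the dimethylallyl cation is captured at its primary end by C8, the only free position of ring A and activated by three oxygens (two ortho, one para) against one for ring B; both oxygens flanking C8 are etherified, so the usual acid cyclisation of an ortho-prenylphenol to a chroman cannot occur, and no stereocentre is formed.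

**Step 4**
Reactants: 8 1-[5-hydroxy-7-methoxy-2,2-dimethyl-8-(3-methylbut-2-en-1-yl)-2H-chromen-6-yl]-2-(4-hydroxyphenyl)ethan-1-one
Product: 10 1-[5-hydroxy-7-methoxy-2,2-dimethyl-8-(3-methylbut-2-en-1-yl)-2H-chromen-6-yl]-2-(4-hydroxyphenyl)ethane-1,2-dione (target CNP0184805.0), via alpha-hydroperoxy ketone 9 (not isolated)
Conditions: Cu(OAc)2 (10 mol %), 1,10-phenanthroline (10 mol %), DABCO (30 mol %), O2 (1 atm), DMF, 35 °C, 12 h; then aq citric acid wash
Reagents that add atoms: dioxygen, O=O
Why: Proposed new method: self-templated aerobic methylene oxygenation, in which the chelated 5-OH/ketone pair of 8 serves as the O,O-ligand of a cationic phenanthroline complex of divalent copper, so that only the flanking CH2 becomes acidic enough for acetate/DABCO to enolise it while the ring B phenol stays protonated; inner-sphere electron transfer then gives monovalent copper and a captodatively stabilised alpha-keto benzylic radical delocalised into the 4-hydroxyphenyl ring, O2 capture and recombination with copper give the copper-bound form of 9, and base-induced Kornblum–DeLaMare-type loss of water creates the new C=O, while any benzoin formed by O–O reduction is carried on to the same diketone by the same catalyst; no electrophilic oxygen-transfer agent, halogen or free alkoxyl radical is present, so the prenyl and chromene olefins should survive; the closest known reaction types are the amine-base or copper-salt promoted aerobic oxidation of simple protected deoxybenzoins to benzils and the Cu(OAc)2 oxidation of benzoins, neither of which has been shown on an unprotected, olefin-bearing polyphenolic deoxybenzoin or with the substrate acting as ligand; the transient stereocentre of 9 is racemic and is destroyed.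

**Compound list**
1 | 5-methoxyresorcinol (5-methoxybenzene-1,3-diol) | COc1cc(O)cc(O)c1 | starting material
2 | 4-hydroxyphenylacetic acid | OC(=O)Cc1ccc(O)cc1 | starting material
3 | 1-(2,4-dihydroxy-6-methoxyphenyl)-2-(4-hydroxyphenyl)ethan-1-one | COc1cc(O)cc(O)c1C(=O)Cc1ccc(O)cc1 | intermediate
4 | 3-methylbut-2-enal (prenal) | CC(C)=CC=O | starting material
5 | (6Z)-5-hydroxy-4-[(4-hydroxyphenyl)acetyl]-3-methoxy-6-(3-methylbut-2-en-1-ylidene)cyclohexa-2,4-dien-1-one (ortho-quinone methide, not isolated) | O=C1C=C(OC)C(C(=O)Cc2ccc(O)cc2)=C(O)/C1=C/C=C(C)C | intermediate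
6 | 1-(5-hydroxy-7-methoxy-2,2-dimethyl-2H-chromen-6-yl)-2-(4-hydroxyphenyl)ethan-1-one | COc1cc2c(c(O)c1C(=O)Cc1ccc(O)cc1)C=CC(C)(C)O2 | intermediate
7 | 2-methylbut-3-en-2-ol | CC(C)(O)C=C | starting material
8 | 1-[5-hydroxy-7-methoxy-2,2-dimethyl-8-(3-methylbut-2-en-1-yl)-2H-chromen-6-yl]-2-(4-hydroxyphenyl)ethan-1-one | COc1c(CC=C(C)C)c2c(c(O)c1C(=O)Cc1ccc(O)cc1)C=CC(C)(C)O2 | intermediate
9 | 2-hydroperoxy-1-[5-hydroxy-7-methoxy-2,2-dimethyl-8-(3-methylbut-2-en-1-yl)-2H-chromen-6-yl]-2-(4-hydroxyphenyl)ethan-1-one (racemic, not isolated) | COc1c(CC=C(C)C)c2c(c(O)c1C(=O)C(OO)c1ccc(O)cc1)C=CC(C)(C)O2 | intermediate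
10 | 1-[5-hydroxy-7-methoxy-2,2-dimethyl-8-(3-methylbut-2-en-1-yl)-2H-chromen-6-yl]-2-(4-hydroxyphenyl)ethane-1,2-dione (achiral) | COc1c(CC=C(C)C)c2c(c(O)c1C(=O)C(=O)c1ccc(O)cc1)C=CC(C)(C)O2 | target

**Total step count:** 4. **Longest linear sequence:** 4.

**Steps most likely to fail**

Step 4 (the proposed new step). The risks are oxidative C–C cleavage of 9 or of the diketone to two carboxylic acids, copper-mediated coupling of the ring B phenol, and catalyst inhibition by the chelating product. The fallback uses known closed-shell chemistry through a C–N bond and sets out from 8. An Ehrlich–Sachs condensation with N,N-dimethyl-4-nitrosoaniline (CN(C)c1ccc(N=O)cc1; NaOEt, EtOH, 25 °C) gives the mono-anil 2-{[4-(dimethylamino)phenyl]imino}-1-[5-hydroxy-7-methoxy-2,2-dimethyl-8-(3-methylbut-2-en-1-yl)-2H-chromen-6-yl]-2-(4-hydroxyphenyl)ethan-1-one F1. Mild hydrolysis of the imine (1 M aq HCl, THF, 0 °C) comes back to the route at 10.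

Step 3. The risks are attack of the allyl cation on the electron-rich chromene C3=C4 bond, reversible O-prenylation of ring B, and low conversion. The fallback replaces cationic alkylation by halogenation and cross-coupling and sets out from 6. Iodination at the same most activated carbon (N-iodosuccinimide, MeCN, 0 °C) gives 1-(5-hydroxy-8-iodo-7-methoxy-2,2-dimethyl-2H-chromen-6-yl)-2-(4-hydroxyphenyl)ethan-1-one F2. A Migita–Kosugi–Stille coupling with tributyl(3-methylbut-2-en-1-yl)stannane (CCCC[Sn](CCCC)(CCCC)CC=C(C)C; Pd(PPh3)4 as the zerovalent palladium source, LiCl, DMF, 80 °C) comes back to the route at 8.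

Step 1. The risk is that the reversible, chelation-driven BF3 conditions favour the symmetrical 2,6-dihydroxy-4-methoxy ketone. The fallback is an irreversible Houben–Hoesch reaction with a nitrilium electrophile and sets out from 1. Treatment with 4-hydroxyphenylacetonitrile (N#CCc1ccc(O)cc1; ZnCl2, dry HCl, Et2O, 0 °C) attacks para to a free OH under kinetic control and precipitates 1-(2,4-dihydroxy-6-methoxyphenyl)-2-(4-hydroxyphenyl)ethan-1-iminium chloride F3. Boiling F3 in water comes back to the route at 3.

**Further compounds**
F1 | step 4 | 2-{[4-(dimethylamino)phenyl]imino}-1-[5-hydroxy-7-methoxy-2,2-dimethyl-8-(3-methylbut-2-en-1-yl)-2H-chromen-6-yl]-2-(4-hydroxyphenyl)ethan-1-one (E/Z mixture at C=N) | COc1c(CC=C(C)C)c2c(c(O)c1C(=O)C(=Nc1ccc(N(C)C)cc1)c1ccc(O)cc1)C=CC(C)(C)O2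
F2 | step 3 | 1-(5-hydroxy-8-iodo-7-methoxy-2,2-dimethyl-2H-chromen-6-yl)-2-(4-hydroxyphenyl)ethan-1-one | COc1c(I)c2c(c(O)c1C(=O)Cc1ccc(O)cc1)C=CC(C)(C)O2
F3 | step 1 | 1-(2,4-dihydroxy-6-methoxyphenyl)-2-(4-hydroxyphenyl)ethan-1-iminium chloride | COc1cc(O)cc(O)c1C(=[NH2+])Cc1ccc(O)cc1.[Cl-]
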